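All runs were generated by integration for an exercise.

We decide to compare the runs at their last reading, 12.0 h, and to fold them into one number.

| flask | solid substrate | partner | remark | time |
|---|---|---|---|---|
| Wednesday's | 0.42 M | 0.945 M | run made earlier |  |
| Thursday's | 0.95 M | 0.945 M | run made earlier |  |
| Saturday's | 0.63 M | 1.9 M | run made earlier |  |
| flask | 0.63 M | 0.945 M |  | 10 h |

- Wednesday's (time / h: target / %, solid product / %): 1.50: 2.2, 0; 4.00: 6.1, 0; 8.00: 14.5, 0; 12.0: 17.8, 0
- Thursday's (time / h: target / %, solid product / %): 1.00: 0, 0; 2.00: 0.1, 0.1; 5.00: 4.8, 0.9; 12.0: 12.3, 0
- Saturday's (time / h: target / %, solid product / %): 1.00: 2.3, 0.2; 2.00: 1.7, 0; 5.00: 6.4, 0; 12.0: 15.2, 0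

(each reading ± 1 percentage point)

- what is said of target includes solid product
- solid substrate, solid product is a solid; its amount is given per volume of the solution
- at the start none of the solid substrate is in solution
- dissolved substrate means what is dissolved; the solid is not counted in it

* target and solid product together at 10 h, in percent of the solid substrate charged
* concentration of dissolved substrate in solution at 10 h, in percent of saturation

Wednesday's run gives 17.8 % of its charge as target, and Thursday's, with more solid substrate and the same partner, gives 12.3 %. From these two readings we get n = 0.453, the loading exponent: the power of the charge of solid substrate with which percent yield falls at a fixed time and a fixed charge of partner. An exponent of zero means the same percent from any charge, as in a first-order step, and one means the same molarity of target.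

For our flask, n gives 14.8 % at 12.0 h. Is one number enough? Saturday's run, with this charge and twice the partner, read 15.2 %, which is 0.40 percentage points away and inside the scatter, so we carry no term for partner. Wednesday's target grew 2.92 times over 3.00 times the time, so we go round once more, scaling to 10 h, and commit to 12.3 %. The runs report no concentration of dissolved substrate, so n gives no saturation.

The forecast says 12.7 % for the yield and 10 % of saturation, on the ground that “Rate rises with solid loading, roughly as its square root”; its yield is close to ours but is not our number.

The flask gives a yield of 11.0 % and 50.7 % of saturation.

    dissolved substrate + partner → target (k = 0.430 /M/h)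
    solid substrate ⇌ dissolved substrate, rate k2*(cs2 - [dissolved substrate]) while solid is left; crystals form when [dissolved substrate] > cs2 (solubility = 0.280 M, k = 0.150 /h)
    solid product ⇌ target, rate k3*(cs3 - [target]) while solid is left; crystals form when [target] > cs3 (solubility = 0.250 M, k = 1.80 /h)
    2 partner → homo dimer (k = 0.440 /M/h)
    2 dissolved substrate → side product (k = 0.300 /M/h)

Our yield stands 1.3 points above the flask's, and the flask's saturation stands 41 points above the forecast's. We now carry n to the neighbouring flask with 0.16 M of solid substrate, a charge below Wednesday's, with the same partner and time. There n gives 23.0 %, whereas that neighbour gives 37.3 %, which is 14 points more. At 10.0 h that neighbour holds 0 % of solid substrate, against 56.2 % in our flask, and 22.3 % of its charge stands as side product.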